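# Proposed synthesis of CNP0328260.1: (2S)-5,7-dihydroxy-2-(8-hydroxy-2,2-dimethyl-7-prenyl-2H-chromen-6-yl)-8-prenylchroman-4-one

Flavanone numbering is used for the target and late intermediates (O1, C2, C3, C4, C4a, C5–C8, C8a; ring B C1'–C6'). Prenyl = 3-methylbut-2-en-1-yl, MOM = methoxymethyl, TBS = tert-butyldimethylsilyl.

## Analysis of the target

The target is a flavanone: ring A (C4a to C8a) carries hydroxyls at C5 and C7 and a prenyl group at C8, ring C is the dihydropyranone (O1, C2, C3, C4=O), and ring B is bonded through C1' to C2. Ring B is also the benzo ring of a 2,2-dimethyl-2H-chromene (ring oxygen on C4', vinyl carbon on C5') with a free hydroxyl at C3' and a second prenyl group at C2', so only C6' is unsubstituted and C1' is flanked by the C2' prenyl group. C2 is the only stereocenter (S); there is no second center to relay from, so a catalyst or reagent must set it. C2 is benzylic, bonded to O1 and β to the C4 carbonyl, so base can open ring C by a retro-oxa-Michael reaction and close it again with loss of configuration. The sensitive groups are the two prenyl double bonds (each ortho to a phenol oxygen that adds to it under strong acid), the chromene double bond and three phenols; they exclude hydrogenolysis, strong acid and strong oxidants late in the route. Three things make the synthesis hard: the prenyl group must go to C8 and not C6 on a ring whose two oxygens ortho to C4a (O1 and O5) are nearly alike, the bond formation at C2 must tolerate the crowded ring B, and C2 must be set late and without base. The plan rests on C4: it is a carbonyl carbon on C4a between C5–OH and C8a–O1, so with C4 as a formyl group ring A is a salicylaldehyde whose other ortho oxygen O1 can carry C2=C3 as a 1-arylvinyl ether, and adding the formyl C–H across that alkene makes C3–C4, the C2–H bond and ring C in one step.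

## Retrosynthetic reasoning

**24 to 23.** Only two acetal C–O bonds are cut: 23 is the 7,3'-bis(methoxymethyl) ether of the target. These two phenols need a group that survives carbonate, hydride, fluoride, a titanium alkylidene and a rhodium hydride and comes off without base. O5 is left unprotected in 23 on purpose.

**23 to 22.** Ring C is opened at C3–C4. Cutting O1–C2 instead would lead to an oxa-Michael closure, which is reversible and puts C2 under thermodynamic control. Cutting C2–C1' would ask a ring B nucleophile with an ortho prenyl group to add to a chromone. The C3–C4 cut, with one hydrogen moved from C2 back to C4, gives the isomer 22, a salicylaldehyde with a 1-arylvinyl ether on O1. Forward, a chiral rhodium bisphosphine cation must insert into the formyl C–H bond, deliver that hydrogen to one face of C2 and join C3 to C4. The gain is that ring, ketone and stereocenter appear together, with no stoichiometric reagent and no base. The free 5-OH is kept because its hydrogen bond to the formyl oxygen fixes the aldehyde with its C–H pointing toward O1 and the enol ether. It is not converted to a phenoxide: a rhodium phenoxide would hold the acyl metal on the C5 side of C4, where C3 cannot be reached.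

**22 to 20.** The C8–CH2 bond of the ring A prenyl group is cut and the prenyl group is returned to O5, giving aryl prenyl ether 20. Forward, two successive [3,3] shifts (O5 to C6, then C6 to C8) must run under conditions the enol ether tolerates. The gain is twofold: the prenyl group protects O5 through the fragment union and then becomes the C8 substituent while freeing the 5-OH, and C8 (para to O5) is selected by the mechanism.

**20 to 18.** No skeletal bond is cut; 20, 19 and 18 differ only at the formyl carbon (aldehyde, alcohol, silyl ether). The enol ether is made by methylenating an ester carbonyl, and a formyl group would be methylenated first, so this carbon is carried as a silylated hydroxymethyl group and oxidised only after the enol ether exists.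

**18 to 10 and 16.** The methylene carbon C3 is removed (18 from ester 17 by carbonyl methylenation), then the O1–C2 acyl bond is cut (17 from acid 10 and phenol 16). This is the convergent cut, between two fragments of similar size, and an aryl ester is a more reliable C–O bond to make than a 1-arylvinyl aryl ether by direct coupling.

**16 to 11 and 13.** 16 comes from diol 15 (silylation), 15 from aldehyde 14 (reduction), 14 from 12 and prenyl bromide 13, and 12 from 11 by etherification of the para hydroxyl. In 12 the two hydroxyls ortho to the formyl group are equivalent, so one O-prenylation decides, with no selectivity problem, which oxygen becomes O5 and which O1.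

**10 to 1 and 2.** 10 comes from aldehyde 9 (oxidation) and 9 from phenol 8 (protection). In 8 the C2'–CH2 bond of the ring B prenyl group is cut: an aromatic Claisen shift of the 1,1-dimethylallyl ether 7 gives 8, 7 comes from alkyne 6 by semi-hydrogenation, and 6 from phenol 5 and chloride 2. In 5 the pyran ring is cut at C5'–C(vinyl) and O–C(CH3)2: a propargyl Claisen cascade from ether 3, made from 1 and 2. Each rearrangement has only one free ortho position, so the pattern of ring B follows from the mechanism.

## Alternatives that were turned down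

**Alternative 1:** Ring B by two sigmatropic shifts in one flask.
- **Disconnection:** the C2'–CH2 bond of the ring B prenyl group and the pyran ring are cut together, leading to bis-ether A2, 3-[(2-methylbut-3-en-2-yl)oxy]-4-[(2-methylbut-3-yn-2-yl)oxy]benzaldehyde.
- **Forward key step:** heating A2 in N,N-diethylaniline moves the tertiary allyl group from the 3-oxygen to C2 and the tertiary propargyl group from the 4-oxygen to C5, where a hydrogen shift and an oxa-electrocyclisation close the pyran. The product A1, 8-hydroxy-2,2-dimethyl-7-prenyl-2H-chromene-6-carbaldehyde, is identical with 8 of the route below.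
- **For it:** each ether has one free ortho position, so the substitution pattern is fixed by mechanism, and no reagent is consumed.
- **Against it:** it does not address C2 or ring C, where the target is difficult. A2 is awkward to assemble: the 4-OH of 1 reacts first, and the tertiary allyl ether cannot be made by semi-hydrogenation once a second propargyl ether is present, so a protecting group or a palladium-catalysed branched O-allylation is needed. The allyl ether rearranges well below the temperature the propargyl ether needs and can lose isoprene if held there.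
- **Comparison:** on step count for ring B it is as good or better (A1 in three operations from 1 with a branched O-allylation, against five for 8). The chosen strategy offers instead two separately controlled rearrangements, and spends its one unprecedented step on the stereocenter. The cascade could later be adopted as a shortcut to 8 without other changes.

**Alternative 2:** C2–C3 by carbenoid C–H insertion.
- **Disconnection:** C2–C3 is cut; C3 becomes the diazo carbon of a diazomethyl ketone on C4 and C2 the benzylic CH2 of a ring B benzyl ether on O1, i.e. diazoketone A4.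
- **Forward key step:** a chiral dirhodium tetracarboxylate of divalent rhodium such as Rh2(PTTL)4, of the enantiomeric series that gives (2S), converts A4 into a carbenoid at C3 that inserts into one of the two enantiotopic C2–H bonds (1,6-insertion). This closes ring C and gives A3, the (2S)-5,7,3'-tris(triisopropylsilyl) ether of the target.
- **For it:** the C–H bond is doubly activated (α to oxygen, benzylic), and the precursor ether comes from a plain O-benzylation. On robustness of the precursor it is the stronger plan.
- **Against it:** a carbenoid from a diazomethyl ketone has no donor group and is unselective; A4 offers it two prenyl double bonds, the chromene double bond and two electron-rich arenes. O1 lies 1,5 to the carbenoid carbon, so oxonium ylide formation and a 1,2-benzyl shift (Stevens type), which would contract ring C to five members, competes directly. Induction by Rh2(PTTL)4 is best established for carbenoids with two stabilising groups. A4 needs acylation of diazomethane by a hindered 2,6-dioxygenated benzoyl chloride beside acid-sensitive prenyl groups, and three silyl ethers must later be removed with fluoride buffered well enough not to open ring C.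
- **Comparison:** both plans let a chiral rhodium catalyst create C2 as ring C closes, in a similar number of steps. The hydroacylation is an isomerisation through a metal hydride that ignores trisubstituted alkenes and needs no diazo compound. It offers chemoselectivity in the ring-closing event in exchange for a more delicate precursor.

**Alternative 3:** Ring A built last.
- **Disconnection:** C8–C8a and C4a–C5 are cut. What remains is the (S)-5-bromo-2-aryl-2,3-dihydropyran-4-one A6 (ring C with C2 and ring B in place); C5–C8 come from the bis(trimethylsilyl) dienol ether A7 of the γ-prenylated acetoacetate A8.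
- **Forward key step:** with ZnCl2 the terminal carbon of A7 (future C8) adds to the oxygen-bearing alkene carbon of A6 (future C8a), the ester carbon (future C5) acylates the α-carbon (future C4a), and loss of HBr and methanol aromatises ring A. The product is A5, the (2S)-3'-O-triisopropylsilyl ether of the target.
- **For it:** the stereocenter would come from a catalytic asymmetric hetero-Diels–Alder reaction, an established class, so on predictability of the enantioselective step it is stronger. The C8 prenyl group is placed by the skeleton of A7 and the 5- and 7-OH appear unprotected; there it is at least as strong.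
- **Against it:** the annulation needs two C–C bonds, an elimination and an aromatisation in one pot. The nucleophilic terminus of A7 is the substituted one, and the electrophilic carbon of A6 is the β-carbon of a vinylogous ester deactivated further by the α-bromine. After the first addition O1 is β to a zinc enolate and can be expelled, and the O1–C2 bond is benzylic to an aryl ring with a para oxygen, so the stereocenter is exposed to ZnCl2 and HBr throughout. HBr is set free beside two ortho-prenyl phenols.
- **Comparison:** the chosen route takes ring A with its three oxygens from commercial 11, makes one C–C bond in the decisive step and creates C2 in that step, never carrying it through Lewis acid or base. Alternative 3 is more convergent on paper and lighter in protecting groups, but its decisive step is a multi-event cascade with less mechanistic backing for this substitution pattern.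

Key step: step 17

## Route

The sense of induction of DTBM-SEGPHOS in step 17 cannot be predicted with confidence; it is to be established on the first run.

Step 1
Reactants: 1 3,4-dihydroxybenzaldehyde; 2 3-chloro-3-methylbut-1-yne
Product: 3 3-hydroxy-4-[(2-methylbut-3-yn-2-yl)oxy]benzaldehyde
Conditions: 2 (1.1 equiv), K2CO3 (1.05 equiv), KI (cat.), CuI (cat.), DMF, 20–40 °C, Ar
Reagents that add atoms: none
Why: Copper-assisted O-alkylation of a phenoxide by a tertiary propargyl chloride; with one equivalent of carbonate only the 4-OH, para to the formyl group and the more acidic, is ionised, and the low temperature keeps the free 3-OH from adding to the alkyne.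

Step 2
Reactants: 3 3-hydroxy-4-[(2-methylbut-3-yn-2-yl)oxy]benzaldehyde
Product: 5 8-hydroxy-2,2-dimethyl-2H-chromene-6-carbaldehyde, via ortho-allenylphenol 4 (not isolated)
Conditions: PhNEt2, 185 °C
Reagents that add atoms: none
Why: Aromatic propargyl Claisen rearrangement to C5, the only free ortho position, gives 4 after tautomerisation; a 1,5-hydrogen shift and a 6π oxa-electrocyclisation then close the dimethylpyran ring.

Step 3
Reactants: 5 8-hydroxy-2,2-dimethyl-2H-chromene-6-carbaldehyde; 2 3-chloro-3-methylbut-1-yne
Product: 6 2,2-dimethyl-8-[(2-methylbut-3-yn-2-yl)oxy]-2H-chromene-6-carbaldehyde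
Conditions: 2 (1.5 equiv), K2CO3, KI (cat.), CuI (cat.), acetone, 55 °C
Reagents that add atoms: none
Why: The same copper-assisted O-alkylation on the single remaining phenol; the aldehyde has no α-hydrogen and is inert to carbonate.

Step 4
Reactants: 6 2,2-dimethyl-8-[(2-methylbut-3-yn-2-yl)oxy]-2H-chromene-6-carbaldehyde
Product: 7 2,2-dimethyl-8-[(2-methylbut-3-en-2-yl)oxy]-2H-chromene-6-carbaldehyde
Conditions: H2 (1 atm), Pd/CaCO3 poisoned with Pb(OAc)2, quinoline, EtOAc, 20 °C
Reagents that add atoms: none
Why: Lindlar semi-hydrogenation stops at the terminal alkene; the poisoned catalyst should leave the conjugated chromene double bond and the aldehyde alone.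

Step 5
Reactants: 7 2,2-dimethyl-8-[(2-methylbut-3-en-2-yl)oxy]-2H-chromene-6-carbaldehyde
Product: 8 8-hydroxy-2,2-dimethyl-7-prenyl-2H-chromene-6-carbaldehyde
Conditions: xylenes, 130 °C
Reagents that add atoms: none
Why: Aromatic Claisen rearrangement: the [3,3] shift of the 1,1-dimethylallyl ether can only go to C7 (C8a carries the ring oxygen) and inverts the allyl unit to the linear prenyl group; tautomerisation restores the phenol.

Step 6
Reactants: 8 8-hydroxy-2,2-dimethyl-7-prenyl-2H-chromene-6-carbaldehyde
Product: 9 8-(methoxymethoxy)-2,2-dimethyl-7-prenyl-2H-chromene-6-carbaldehyde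
Conditions: NaH, MOMCl, DMF, 0 °C
Reagents that add atoms: chloromethyl methyl ether, COCCl
Why: Williamson-type O-alkylation; the sodium phenoxide is reactive enough for the hindered position between the prenyl group and the ring oxygen.

Step 7
Reactants: 9 8-(methoxymethoxy)-2,2-dimethyl-7-prenyl-2H-chromene-6-carbaldehyde
Product: 10 8-(methoxymethoxy)-2,2-dimethyl-7-prenyl-2H-chromene-6-carboxylic acid
Conditions: NaClO2, NaH2PO4, 2-methylbut-2-ene (20 equiv), t-BuOH–H2O, 0 to 20 °C
Reagents that add atoms: sodium chlorite, [Na+].[O-]Cl=O
Why: Pinnick oxidation: buffered chlorite oxidises only the aldehyde, and the large excess of alkene scavenger removes hypochlorous acid before it can reach the prenyl or chromene double bonds; the MOM ether is stable at this pH.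

Step 8
Reactants: 11 2,4,6-trihydroxybenzaldehyde
Product: 12 2,6-dihydroxy-4-(methoxymethoxy)benzaldehyde
Conditions: MOMCl (1.0 equiv), K2CO3 (1.0 equiv), acetone, 0 °C
Reagents that add atoms: chloromethyl methyl ether, COCCl
Why: The 4-OH is para to the formyl group and not hydrogen-bonded, so it is the most acidic and is alkylated first (Williamson-type); the two ortho hydroxyls are held by the carbonyl.

Step 9
Reactants: 12 2,6-dihydroxy-4-(methoxymethoxy)benzaldehyde; 13 prenyl bromide (1-bromo-3-methylbut-2-ene)
Product: 14 2-hydroxy-4-(methoxymethoxy)-6-(prenyloxy)benzaldehyde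
Conditions: 13 (1.05 equiv), K2CO3 (1.1 equiv), acetone, 20–40 °C
Reagents that add atoms: none
Why: Williamson ether synthesis on one of two equivalent hydroxyls; after the first alkylation the remaining hydroxyl is strongly hydrogen-bonded to the carbonyl and reacts much more slowly, so the reaction should stop at the mono-ether.

Step 10
Reactants: 14 2-hydroxy-4-(methoxymethoxy)-6-(prenyloxy)benzaldehyde
Product: 15 2-(hydroxymethyl)-5-(methoxymethoxy)-3-(prenyloxy)phenol
Conditions: NaBH4, THF–MeOH, 0 °C; work-up at pH 7
Reagents that add atoms: none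
Why: Hydride reduction of the aldehyde; the electron-rich salicyl alcohol is kept cold and neutral and taken on at once.

Step 11
Reactants: 15 2-(hydroxymethyl)-5-(methoxymethoxy)-3-(prenyloxy)phenol
Product: 16 2-{[(tert-butyldimethylsilyl)oxy]methyl}-5-(methoxymethoxy)-3-(prenyloxy)phenol
Conditions: TBSCl (1.05 equiv), imidazole, CH2Cl2, −10 °C
Reagents that add atoms: tert-butyldimethylsilyl chloride, CC(C)(C)[Si](C)(C)Cl
Why: Chemoselective silylation: the primary benzylic hydroxyl reacts faster than the ortho-substituted phenol, and the alkyl silyl ether with a free phenol is also the thermodynamically preferred isomer.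

Step 12
Reactants: 10 8-(methoxymethoxy)-2,2-dimethyl-7-prenyl-2H-chromene-6-carboxylic acid; 16 2-{[(tert-butyldimethylsilyl)oxy]methyl}-5-(methoxymethoxy)-3-(prenyloxy)phenol
Product: 17 2-{[(tert-butyldimethylsilyl)oxy]methyl}-5-(methoxymethoxy)-3-(prenyloxy)phenyl 8-(methoxymethoxy)-2,2-dimethyl-7-prenyl-2H-chromene-6-carboxylate
Conditions: DCC, DMAP (20 mol %), CH2Cl2, 0 to 20 °C
Reagents that add atoms: none
Why: Steglich esterification under neutral conditions; the phenol has only one ortho substituent at this stage, because C8 is still unsubstituted.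

Step 13
Reactants: 17 2-{[(tert-butyldimethylsilyl)oxy]methyl}-5-(methoxymethoxy)-3-(prenyloxy)phenyl 8-(methoxymethoxy)-2,2-dimethyl-7-prenyl-2H-chromene-6-carboxylate
Product: 18 tert-butyl{[2-({1-[8-(methoxymethoxy)-2,2-dimethyl-7-prenyl-2H-chromen-6-yl]ethenyl}oxy)-4-(methoxymethoxy)-6-(prenyloxy)phenyl]methoxy}dimethylsilane
Conditions: Cp2TiMe2 (3 equiv), toluene–THF, 70 °C, dark; filtration through basic Al2O3
Reagents that add atoms: dimethyltitanocene Cp2TiMe2, C[Ti](C)(C1C=CC=C1)C1C=CC=C1
Why: Petasis methylenation: thermally generated Cp2Ti=CH2 adds to the ester carbonyl and cycloreverts to the enol ether under non-acidic conditions; the only carbonyl present is the ester, and trisubstituted alkenes, acetals and silyl ethers are not attacked.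

Step 14
Reactants: 18 tert-butyl{[2-({1-[8-(methoxymethoxy)-2,2-dimethyl-7-prenyl-2H-chromen-6-yl]ethenyl}oxy)-4-(methoxymethoxy)-6-(prenyloxy)phenyl]methoxy}dimethylsilane
Product: 19 [2-({1-[8-(methoxymethoxy)-2,2-dimethyl-7-prenyl-2H-chromen-6-yl]ethenyl}oxy)-4-(methoxymethoxy)-6-(prenyloxy)phenyl]methanol
Conditions: TBAF (1.1 equiv), THF, 0 °C
Reagents that add atoms: none
Why: Fluoride cleaves the Si–O bond; the basic medium preserves the acid-labile enol ether and the MOM ethers.

Step 15
Reactants: 19 [2-({1-[8-(methoxymethoxy)-2,2-dimethyl-7-prenyl-2H-chromen-6-yl]ethenyl}oxy)-4-(methoxymethoxy)-6-(prenyloxy)phenyl]methanol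
Product: 20 2-({1-[8-(methoxymethoxy)-2,2-dimethyl-7-prenyl-2H-chromen-6-yl]ethenyl}oxy)-4-(methoxymethoxy)-6-(prenyloxy)benzaldehyde
Conditions: MnO2 (15 equiv), CH2Cl2, 20 °C
Reagents that add atoms: none
Why: Neutral heterogeneous oxidation of an electron-rich benzylic alcohol; it stops at the aldehyde and leaves enol ether and alkenes untouched.

Step 16
Reactants: 20 2-({1-[8-(methoxymethoxy)-2,2-dimethyl-7-prenyl-2H-chromen-6-yl]ethenyl}oxy)-4-(methoxymethoxy)-6-(prenyloxy)benzaldehyde
Product: 22 2-({1-[8-(methoxymethoxy)-2,2-dimethyl-7-prenyl-2H-chromen-6-yl]ethenyl}oxy)-6-hydroxy-4-(methoxymethoxy)-3-prenylbenzaldehyde, via ortho-dienone 21 (not isolated)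
Conditions: Eu(fod)3 (10 mol %), NaHCO3, toluene, 80 °C
Reagents that add atoms: none
Why: Claisen–Cope (para-Claisen) rearrangement: europium chelated between the formyl oxygen and O5 accelerates the [3,3] shift of the prenyl ether to C6 (21), and the Cope shift of the 1,1-dimethylallyl group to C8 should outrun enolisation. Tautomerisation then gives the 5-OH, hydrogen-bonded to the aldehyde, with the prenyl group para to it between O1 and O7.

Step 17
Reactants: 22 2-({1-[8-(methoxymethoxy)-2,2-dimethyl-7-prenyl-2H-chromen-6-yl]ethenyl}oxy)-6-hydroxy-4-(methoxymethoxy)-3-prenylbenzaldehyde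
Product: 23 (2S)-5-hydroxy-7-(methoxymethoxy)-2-[8-(methoxymethoxy)-2,2-dimethyl-7-prenyl-2H-chromen-6-yl]-8-prenyl-2,3-dihydro-4H-chromen-4-one
Conditions: [Rh(cod)2]BF4 (5 mol %), DTBM-SEGPHOS (5.5 mol %; ligand enantiomer chosen for the (2S) flavanone), acetone, H2 (1 atm, 20 min) then Ar purge; 22, acetone, 50 °C; no base
Reagents that add atoms: none
Why: Proposed new method: the cationic bisphosphine complex of monovalent rhodium binds the enol ether C2=C3 and adds the formyl C–H bond oxidatively (the O5–H···O=C hydrogen bond keeps this C–H pointed at O1) to give an acyl hydride of trivalent rhodium; hydride then migrates to C2, rhodium stays on C3 in a seven-membered rhodacycle (Rh, C4, C4a, C8a, O1, C2, C3), and C3–C4 reductive elimination releases the chromanone and the catalyst. The closest known reaction type is the rhodium bisphosphine cyclisation of 4-substituted pent-4-enals to 3-substituted cyclopentanones and its six-ring endo version with ortho-allylbenzaldehydes bearing a 1,1-disubstituted alkene; an aryl 1-arylvinyl ether has not been used as the alkene partner. Ring C closes in a 6-endo-trig mode with respect to C2=C3. C2 is the only new stereocenter and is set under ligand control: hydride must reach the Re face of C2 (O1 > aryl > C3) to give (2S). Regioselectivity (hydride to C2, not C3) is secured by the 1,1-disubstitution: the other insertion would put rhodium on a fully substituted carbon and require reductive elimination to a quaternary center in a five-membered ring, and since insertion is reversible the faster elimination from the primary alkyl decides. Chemoselectivity against decarbonylation and against the two prenyl groups and the chromene alkene is also needed; the tethered enol ether is the only alkene that can chelate to the acyl rhodium, trisubstituted alkenes bind weakly, and the hydrogen bond to the acyl oxygen should slow CO extrusion. No base is used, because a rhodium phenoxide at O5 would lock the acyl metal in a five-membered chelate on the side of C4 away from O1, out of reach of C3, and because base would open ring C of the product and erase C2.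

Step 18
Reactants: 23 (2S)-5-hydroxy-7-(methoxymethoxy)-2-[8-(methoxymethoxy)-2,2-dimethyl-7-prenyl-2H-chromen-6-yl]-8-prenyl-2,3-dihydro-4H-chromen-4-one
Product: 24 (2S)-5,7-dihydroxy-2-(8-hydroxy-2,2-dimethyl-7-prenyl-2H-chromen-6-yl)-8-prenyl-2,3-dihydro-4H-chromen-4-one
Conditions: HCl (0.5 M) in MeOH–THF (4:1), 25 °C, warmed to 40 °C only if needed
Reagents that add atoms: none
Why: Acid-catalysed acetal exchange with methanol removes both aryl MOM groups; dilute acid offers no enolate or phenoxide pathway for opening ring C, so C2 should stay fixed, and the low acid strength limits addition of the phenols to the prenyl groups.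

## Compound list

1 | 3,4-dihydroxybenzaldehyde | O=Cc1ccc(O)c(O)c1 | starting material
2 | 3-chloro-3-methylbut-1-yne | CC(C)(Cl)C#C | starting material
3 | 3-hydroxy-4-[(2-methylbut-3-yn-2-yl)oxy]benzaldehyde | O=Cc1ccc(OC(C)(C)C#C)c(O)c1 | intermediate
4 | 3,4-dihydroxy-5-(3-methylbuta-1,2-dien-1-yl)benzaldehyde (ortho-allenylphenol) | O=Cc1cc(O)c(O)c(C=C=C(C)C)c1 | intermediate (not isolated)
5 | 8-hydroxy-2,2-dimethyl-2H-chromene-6-carbaldehyde | CC1(C)C=Cc2cc(C=O)cc(O)c2O1 | intermediate
6 | 2,2-dimethyl-8-[(2-methylbut-3-yn-2-yl)oxy]-2H-chromene-6-carbaldehyde | CC1(C)C=Cc2cc(C=O)cc(OC(C)(C)C#C)c2O1 | intermediate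
7 | 2,2-dimethyl-8-[(2-methylbut-3-en-2-yl)oxy]-2H-chromene-6-carbaldehyde | CC1(C)C=Cc2cc(C=O)cc(OC(C)(C)C=C)c2O1 | intermediate
8 | 8-hydroxy-2,2-dimethyl-7-(3-methylbut-2-en-1-yl)-2H-chromene-6-carbaldehyde | CC(C)=CCc1c(C=O)cc2C=CC(C)(C)Oc2c1O | intermediate
9 | 8-(methoxymethoxy)-2,2-dimethyl-7-(3-methylbut-2-en-1-yl)-2H-chromene-6-carbaldehyde | CC(C)=CCc1c(C=O)cc2C=CC(C)(C)Oc2c1OCOC | intermediate
10 | 8-(methoxymethoxy)-2,2-dimethyl-7-(3-methylbut-2-en-1-yl)-2H-chromene-6-carboxylic acid | CC(C)=CCc1c(C(=O)O)cc2C=CC(C)(C)Oc2c1OCOC | intermediate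
11 | 2,4,6-trihydroxybenzaldehyde | O=Cc1c(O)cc(O)cc1O | starting material
12 | 2,6-dihydroxy-4-(methoxymethoxy)benzaldehyde | O=Cc1c(O)cc(OCOC)cc1O | intermediate
13 | prenyl bromide (1-bromo-3-methylbut-2-ene) | CC(C)=CCBr | starting material
14 | 2-hydroxy-4-(methoxymethoxy)-6-[(3-methylbut-2-en-1-yl)oxy]benzaldehyde | O=Cc1c(O)cc(OCOC)cc1OCC=C(C)C | intermediate
15 | 2-(hydroxymethyl)-5-(methoxymethoxy)-3-[(3-methylbut-2-en-1-yl)oxy]phenol | OCc1c(O)cc(OCOC)cc1OCC=C(C)C | intermediate
16 | 2-{[(tert-butyldimethylsilyl)oxy]methyl}-5-(methoxymethoxy)-3-[(3-methylbut-2-en-1-yl)oxy]phenol | CC(C)(C)[Si](C)(C)OCc1c(O)cc(OCOC)cc1OCC=C(C)C | intermediate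
17 | 2-{[(tert-butyldimethylsilyl)oxy]methyl}-5-(methoxymethoxy)-3-(prenyloxy)phenyl 8-(methoxymethoxy)-2,2-dimethyl-7-prenyl-2H-chromene-6-carboxylate | CC(C)=CCc1c(C(=O)Oc3cc(OCOC)cc(OCC=C(C)C)c3CO[Si](C)(C)C(C)(C)C)cc2C=CC(C)(C)Oc2c1OCOC | intermediate
18 | tert-butyl{[2-({1-[8-(methoxymethoxy)-2,2-dimethyl-7-prenyl-2H-chromen-6-yl]ethenyl}oxy)-4-(methoxymethoxy)-6-(prenyloxy)phenyl]methoxy}dimethylsilane | CC(C)=CCc1c(C(=C)Oc3cc(OCOC)cc(OCC=C(C)C)c3CO[Si](C)(C)C(C)(C)C)cc2C=CC(C)(C)Oc2c1OCOC | intermediate
19 | [2-({1-[8-(methoxymethoxy)-2,2-dimethyl-7-prenyl-2H-chromen-6-yl]ethenyl}oxy)-4-(methoxymethoxy)-6-(prenyloxy)phenyl]methanol | CC(C)=CCc1c(C(=C)Oc3cc(OCOC)cc(OCC=C(C)C)c3CO)cc2C=CC(C)(C)Oc2c1OCOC | intermediate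
20 | 2-({1-[8-(methoxymethoxy)-2,2-dimethyl-7-prenyl-2H-chromen-6-yl]ethenyl}oxy)-4-(methoxymethoxy)-6-(prenyloxy)benzaldehyde | CC(C)=CCc1c(C(=C)Oc3cc(OCOC)cc(OCC=C(C)C)c3C=O)cc2C=CC(C)(C)Oc2c1OCOC | intermediate
21 | 2-({1-[8-(methoxymethoxy)-2,2-dimethyl-7-prenyl-2H-chromen-6-yl]ethenyl}oxy)-4-(methoxymethoxy)-5-(2-methylbut-3-en-2-yl)-6-oxocyclohexa-1,3-diene-1-carbaldehyde (ortho-dienone, racemic at the sp3 carbon) | C=CC(C)(C)C1C(OCOC)=CC(OC(=C)c2cc3C=CC(C)(C)Oc3c(OCOC)c2CC=C(C)C)=C(C=O)C1=O | intermediate (not isolated)
22 | 2-({1-[8-(methoxymethoxy)-2,2-dimethyl-7-prenyl-2H-chromen-6-yl]ethenyl}oxy)-6-hydroxy-4-(methoxymethoxy)-3-prenylbenzaldehyde | CC(C)=CCc1c(C(=C)Oc3c(CC=C(C)C)c(OCOC)cc(O)c3C=O)cc2c(c1OCOC)OC(C)(C)C=C2 | intermediate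
23 | (2S)-5-hydroxy-7-(methoxymethoxy)-2-[8-(methoxymethoxy)-2,2-dimethyl-7-prenyl-2H-chromen-6-yl]-8-prenyl-2,3-dihydro-4H-chromen-4-one | CC(C)=CCc1c([C@@H]2CC(=O)c3c(O)cc(OCOC)c(CC=C(C)C)c3O2)cc2c(c1OCOC)OC(C)(C)C=C2 | intermediate
24 | (2S)-5,7-dihydroxy-2-(8-hydroxy-2,2-dimethyl-7-prenyl-2H-chromen-6-yl)-8-prenyl-2,3-dihydro-4H-chromen-4-one (CNP0328260.1) | CC(C)=CCc1c([C@@H]2CC(=O)c3c(O)cc(O)c(CC=C(C)C)c3O2)cc2c(c1O)OC(C)(C)C=C2 | target

## Step count and least certain steps

Total: 18 steps. Longest linear sequence: 14 steps (steps 1–7, then 12–18, from 1). The ring A branch (steps 8–11) joins at step 12.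

**Step 17 (key step).** The most likely failure is decarbonylation of the acyl rhodium hydride, which ends with the metal as an inactive carbonyl complex. The seven-membered rhodacycle forms more slowly than the six-membered ones of the precedents, and the enol ether is crowded by two ortho prenyl groups. Insertion with hydride going to C3, or weak discrimination between the two faces of C2 (an aryloxy and an aryl group of similar size), would also defeat the step. The fallback uses known chemistry, sets out from 14 and 9 and rejoins at 23:
- MeMgBr (2.2 equiv, THF, 0 °C) converts 14 into 2-(1-hydroxyethyl)-5-(methoxymethoxy)-3-(prenyloxy)phenol F1, which MnO2 oxidises to 1-[2-hydroxy-4-(methoxymethoxy)-6-(prenyloxy)phenyl]ethanone F2.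
- Claisen–Schmidt condensation of F2 with 9 (KOH, EtOH, 20 °C) gives the (E)-2'-hydroxychalcone F3.
- NaOAc in refluxing EtOH closes F3 by oxa-Michael addition through its only free hydroxyl to the racemic 5-O-prenyl flavanone F4.
- Eu(fod)3 (toluene, 80 °C) moves the prenyl group to C8 to give racemic 23, F5.
- Preparative HPLC on amylose tris(3,5-dimethylphenylcarbamate) separates (2S)-23 from the (2R) enantiomer F6, which can be racemised with NaOAc and recycled.

**Step 16.** The rearrangement may stop after the first shift (enolisation of 21 leaves a 1,1-dimethylallyl group at C6), or the europium Lewis acid may promote addition of the enol ether to the neighbouring aldehyde. The fallback reverses the order of events: 20 is cyclised under the conditions of step 17 to the (2S)-5-O-prenyl flavanone F7, and the Eu(fod)3 Claisen–Cope rearrangement is then run on this chromanone, a substrate class on which it is established. It rejoins at 23.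

**Step 13.** Methylenation of the ortho-substituted aryl ester may be slower than thermal decay of Cp2TiMe2, and the enol ether may hydrolyse on acidic supports. The fallback makes the C–O bond by cross-coupling, from 9 and 16 to 18:
- MeMgBr converts 9 into 1-[8-(methoxymethoxy)-2,2-dimethyl-7-prenyl-2H-chromen-6-yl]ethanol F8.
- MnO2 gives the methyl ketone F9.
- KN(SiMe3)2 and PhNTf2 (THF, −78 °C) give the 1-arylvinyl triflate F10.
- F10 is coupled with phenol 16 using Pd2(dba)3, 2-(di-tert-butylphosphino)biphenyl and K3PO4 in toluene at 80 °C (zerovalent palladium).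

**Step 10.** The electron-rich salicyl alcohol may lose its benzylic oxygen through ortho-quinone methide formation, seen as over-reduction or self-condensation, and in step 11 some silylation may occur on the phenol. The fallback avoids free 15: 14 is silylated on the phenol (TBSCl, imidazole, DMF) to 2-[(tert-butyldimethylsilyl)oxy]-4-(methoxymethoxy)-6-(prenyloxy)benzaldehyde F11. Reduction with NaBH4 in THF–MeOH then generates the benzylic alkoxide, to which the silyl group migrates (1,5 O-to-O shift driven by phenoxide formation), giving 16 directly.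

**Step 18.** Acid may add the 7-OH or 3'-OH to the adjacent prenyl group (ring closure to a chroman) before the less basic 7-O-MOM group, on a vinylogous ester oxygen, is fully cleaved. The fallback replaces protic acidolysis by silyl transfer under amine buffering. Compound 23 is treated with TMSOTf and 2,2'-bipyridyl in CH2Cl2 at 0 °C, which exchanges both MOM groups for trimethylsilyl groups and silylates the 5-OH, giving the tris(trimethylsilyl) ether F12. Addition of water then hydrolyses F12 to 24.

## Further compounds

F1 | step 17 | 2-(1-hydroxyethyl)-5-(methoxymethoxy)-3-(prenyloxy)phenol (racemic) | CC(O)c1c(O)cc(OCOC)cc1OCC=C(C)C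
F2 | step 17 | 1-[2-hydroxy-4-(methoxymethoxy)-6-(prenyloxy)phenyl]ethanone | CC(=O)c1c(O)cc(OCOC)cc1OCC=C(C)C
F3 | step 17 | (E)-1-[2-hydroxy-4-(methoxymethoxy)-6-(prenyloxy)phenyl]-3-[8-(methoxymethoxy)-2,2-dimethyl-7-prenyl-2H-chromen-6-yl]prop-2-en-1-one | CC(C)=CCc1c(/C=C/C(=O)c3c(O)cc(OCOC)cc3OCC=C(C)C)cc2C=CC(C)(C)Oc2c1OCOC
F4 | step 17 | rac-7-(methoxymethoxy)-2-[8-(methoxymethoxy)-2,2-dimethyl-7-prenyl-2H-chromen-6-yl]-5-(prenyloxy)-2,3-dihydro-4H-chromen-4-one | CC(C)=CCc1c(C2CC(=O)c3c(OCC=C(C)C)cc(OCOC)cc3O2)cc2C=CC(C)(C)Oc2c1OCOC
F5 | step 17 | rac-5-hydroxy-7-(methoxymethoxy)-2-[8-(methoxymethoxy)-2,2-dimethyl-7-prenyl-2H-chromen-6-yl]-8-prenyl-2,3-dihydro-4H-chromen-4-one (racemic 23) | CC(C)=CCc1c(C2CC(=O)c3c(O)cc(OCOC)c(CC=C(C)C)c3O2)cc2c(c1OCOC)OC(C)(C)C=C2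
F6 | step 17 | (2R)-5-hydroxy-7-(methoxymethoxy)-2-[8-(methoxymethoxy)-2,2-dimethyl-7-prenyl-2H-chromen-6-yl]-8-prenyl-2,3-dihydro-4H-chromen-4-one | CC(C)=CCc1c([C@H]2CC(=O)c3c(O)cc(OCOC)c(CC=C(C)C)c3O2)cc2c(c1OCOC)OC(C)(C)C=C2
F7 | step 16 | (2S)-7-(methoxymethoxy)-2-[8-(methoxymethoxy)-2,2-dimethyl-7-prenyl-2H-chromen-6-yl]-5-(prenyloxy)-2,3-dihydro-4H-chromen-4-one | CC(C)=CCc1c([C@@H]2CC(=O)c3c(OCC=C(C)C)cc(OCOC)cc3O2)cc2C=CC(C)(C)Oc2c1OCOC
F8 | step 13 | 1-[8-(methoxymethoxy)-2,2-dimethyl-7-prenyl-2H-chromen-6-yl]ethanol (racemic) | CC(O)c1cc2C=CC(C)(C)Oc2c(OCOC)c1CC=C(C)C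
F9 | step 13 | 1-[8-(methoxymethoxy)-2,2-dimethyl-7-prenyl-2H-chromen-6-yl]ethanone | CC(=O)c1cc2C=CC(C)(C)Oc2c(OCOC)c1CC=C(C)C
F10 | step 13 | 1-[8-(methoxymethoxy)-2,2-dimethyl-7-prenyl-2H-chromen-6-yl]ethenyl trifluoromethanesulfonate | C=C(OS(=O)(=O)C(F)(F)F)c1cc2C=CC(C)(C)Oc2c(OCOC)c1CC=C(C)C
F11 | step 10 | 2-[(tert-butyldimethylsilyl)oxy]-4-(methoxymethoxy)-6-(prenyloxy)benzaldehyde | O=Cc1c(O[Si](C)(C)C(C)(C)C)cc(OCOC)cc1OCC=C(C)C
F12 | step 18 | (2S)-2-[2,2-dimethyl-7-prenyl-8-(trimethylsilyloxy)-2H-chromen-6-yl]-8-prenyl-5,7-bis(trimethylsilyloxy)-2,3-dihydro-4H-chromen-4-one | CC(C)=CCc1c([C@@H]2CC(=O)c3c(O[Si](C)(C)C)cc(O[Si](C)(C)C)c(CC=C(C)C)c3O2)cc2c(c1O[Si](C)(C)C)OC(C)(C)C=C2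
A1 | alternative 1 | 8-hydroxy-2,2-dimethyl-7-(3-methylbut-2-en-1-yl)-2H-chromene-6-carbaldehyde | CC(C)=CCc1c(C=O)cc2C=CC(C)(C)Oc2c1O
A2 | alternative 1 | 3-[(2-methylbut-3-en-2-yl)oxy]-4-[(2-methylbut-3-yn-2-yl)oxy]benzaldehyde | C=CC(C)(C)Oc1cc(C=O)ccc1OC(C)(C)C#C
A3 | alternative 2 | (2S)-2-[2,2-dimethyl-7-prenyl-8-(triisopropylsilyloxy)-2H-chromen-6-yl]-8-prenyl-5,7-bis(triisopropylsilyloxy)-2,3-dihydro-4H-chromen-4-one | CC(C)=CCc1c([C@@H]2CC(=O)c3c(O[Si](C(C)C)(C(C)C)C(C)C)cc(O[Si](C(C)C)(C(C)C)C(C)C)c(CC=C(C)C)c3O2)cc2c(c1O[Si](C(C)C)(C(C)C)C(C)C)OC(C)(C)C=C2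
A4 | alternative 2 | 2-diazo-1-[2-{[2,2-dimethyl-7-prenyl-8-(triisopropylsilyloxy)-2H-chromen-6-yl]methoxy}-3-prenyl-4,6-bis(triisopropylsilyloxy)phenyl]ethanone | [N-]=[N+]=CC(=O)c1c(O[Si](C(C)C)(C(C)C)C(C)C)cc(O[Si](C(C)C)(C(C)C)C(C)C)c(CC=C(C)C)c1OCc1cc2C=CC(C)(C)Oc2c(O[Si](C(C)C)(C(C)C)C(C)C)c1CC=C(C)C
A5 | alternative 3 | (2S)-2-[2,2-dimethyl-7-prenyl-8-(triisopropylsilyloxy)-2H-chromen-6-yl]-5,7-dihydroxy-8-prenyl-2,3-dihydro-4H-chromen-4-one | CC(C)=CCc1c([C@@H]2CC(=O)c3c(O)cc(O)c(CC=C(C)C)c3O2)cc2c(c1O[Si](C(C)C)(C(C)C)C(C)C)OC(C)(C)C=C2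
A6 | alternative 3 | (2S)-5-bromo-2-[2,2-dimethyl-7-prenyl-8-(triisopropylsilyloxy)-2H-chromen-6-yl]-2,3-dihydro-4H-pyran-4-one | CC(C)=CCc1c([C@@H]2CC(=O)C(Br)=CO2)cc2c(c1O[Si](C(C)C)(C(C)C)C(C)C)OC(C)(C)C=C2
A7 | alternative 3 | 1-methoxy-7-methyl-1,3-bis(trimethylsilyloxy)octa-1,3,6-triene | COC(O[Si](C)(C)C)=CC(O[Si](C)(C)C)=CCC=C(C)C
A8 | alternative 3 | methyl 7-methyl-3-oxooct-6-enoate | COC(=O)CC(=O)CCC=C(C)C
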